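The earlier runs and the new flask are calculated with made-up constants; the scatter is artificial.

The slow part of your flasks was where I looked: in the beta run solvolysis product climbed from 20.1% to 49.3% between 30.0 min and 90.0 min, while target read 14.1% and then 16.1%.

| flask | substrate | first nucleophile | second nucleophile | remark | time |
|---|---|---|---|---|---|
| eta | 0.048 M | 0.096 M | 0.0456 M | run made earlier |  |
| beta | 0.048 M | 0.096 M | 0.023 M | run made earlier |  |
| theta | 0.048 M | 0.096 M | 0.091 M | run made earlier |  |
| epsilon | 0.096 M | 0.096 M | 0.0456 M | run made earlier |  |
| Thursday's | 0.048 M | 0.0960 M | 0.0456 M | everything together at the start | 1.5 h |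
| Sunday's | 0.048 M (fed, over 20 min) | 0.0960 M | 0.0456 M | all else is in the flask from the start; the feed brings no volume worth counting | 1.5 h |
| Tuesday's | 0.048 M | 0.0960 M (fed, over 20 min) | 0.0456 M | all else is in the flask from the start; the feed brings no volume worth counting | 1.5 h |

- eta (time / min: solvolysis product / %, target / %): 10.0: 3.1, 11.5; 20.0: 9.3, 13.3; 25.0: 12.5, 14.5; 40.0: 21.7, 14.4; 50.0: 27.1, 13.6
- beta (time / min: solvolysis product / %, target / %): 6.00: 1.3, 7.7; 20.0: 10.5, 15.4; 30.0: 20.1, 14.1; 50.0: 34.5, 15.1; 60.0: 39.2, 14.3; 90.0: 49.3, 16.1
- theta (time / min: solvolysis product / %, target / %): 6.00: 0.6, 7.2; 20.0: 7.2, 11.8; 30.0: 12.1, 12.9; 50.0: 19.3, 12.0; 60.0: 22.8, 12.8; 90.0: 28.9, 11.7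
- epsilon (time / min: solvolysis product / %, target / %): 8.00: 3.2, 8.8; 25.0: 13.2, 12.4; 40.0: 23.7, 13.2; 60.0: 33.2, 12.8; 90.0: 42.2, 12.3

(scatter of a reading: 0.5 percentage points)

- a reading or a percentage of target counts all its forms, free or not

* the flask that comes out highest in amount of solvolysis product, in percent of the substrate charged; "all alike" if 1.5 percentage points covers them all (Thursday's / Sunday's / Tuesday's / all alike)
* amount of solvolysis product at the end, in percent of the substrate charged, Thursday's
* amount of solvolysis product at the end, in percent of the substrate charged, Sunday's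
* amount of solvolysis product at the end, in percent of the substrate charged, Tuesday's

So I followed one molecule that had not become target. At its fork it became solvolysis product or was lost to second nucleophile. Over that stretch beta gained 29 percentage points and theta 17 points, a ratio g of 1.74. From that ratio I reckoned a selectivity factor per molar, sel:

sel = (g − 1) / (c(second nucleophile, theta) − g × c(second nucleophile, beta)) = 14.5 M⁻¹

share = 1 / (1 + sel × c(second nucleophile)) = 0.603 at the charge of 0.0456 M

I called this the solvolysis share: the chance that a molecule not taken as target ends as solvolysis product. My ceiling for a flask was: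

ceiling = share × (whole charge − target)

With eta's plateau reading that gave Thursday's 51.6%. Beta had reached 78.3% of its own ceiling by 90.0 min, so I said 40.4% for Thursday's.

Eta's target, 0.00691 M, was far less than the charge of first nucleophile, yet its readings had stopped rising by 25.0 min. I took it that first nucleophile was leaving by another road. Sunday's fed substrate should then find less of it, and Tuesday's feed should keep it longer. I put Sunday's highest and Tuesday's lowest.

Your forecast put Thursday's on top, with 38% for Thursday's, 35% for Sunday's and 26% for Tuesday's, and said of Tuesday's that “the branch probably shifts away from product”. We parted on the top place, and on that branch: I held the share fixed across the three flasks.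

The simulation put Sunday's highest.

    intermediate → solvolysis product (k = 0.00199 s⁻¹)
    substrate + target ⇌ idle adduct, settled at all times (K = 46.0 M⁻¹)
    second nucleophile + intermediate → other capture product (k = 0.0395 M⁻¹ s⁻¹)
    first nucleophile → decomposed reagent (k = 0.00339 s⁻¹)
    first nucleophile + intermediate → target (k = 0.225 M⁻¹ s⁻¹)
    substrate → intermediate (k = 4.19 × 10⁻⁴ s⁻¹)

Sunday's gave 45.0%, Thursday's 39.8% and Tuesday's 34.3%. Target at the end stood at 4.75% in Sunday's, against 14.1% in Thursday's and 21.4% in Tuesday's. For Sunday's, the share times what target left gives 57.4%, and at 15.0 h that flask stood at 56.0%. For Tuesday's, the same product gives 47.3%, and at 15.0 h that flask stood at 45.3%.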